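The route disconnects the O1–C2 bond of ring C. Because C2 is benzylic and para to the ring B oxygen, and C4 carries both ring A and C8 of the epicatechin unit, a tertiary allylic alcohol spanning C4–C3–C2 ionises readily to a delocalised cation. A chiral N-triflylphosphoramide then lets the ring A phenol close on C2, forming ring C as a 2H-chromene and fixing C2 in one operation. C4 and C3 are relayed from C2 by hydroboration and ketone reduction. The precursor is a free-phenol 1,1-diaryl cinnamyl alcohol made from an O-allyl-masked chalcone and 8-lithiated pentabenzyl epicatechin.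

Key step: step 8

The catalyst antipode that favours the 2S chromene is the one used.

Ring labels: A, B, C for the upper flavan unit; D (phloroglucinol ring), E (catechol ring) and F (pyran ring) for the epicatechin unit. The upper unit of the target is (2R,3R,4S), with the C2 aryl, the C3 hydroxyl and the C4 epicatechinyl group all on one face. The chromene with the same spatial arrangement at C2 is named 2S because the CIP priorities change.

Step 1
Reactants: 1 2,4-dihydroxyacetophenone
Product: 3 2-allyloxy-4-benzyloxyacetophenone, via 4-benzyloxy-2-hydroxyacetophenone 2 (not isolated)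
Conditions: BnBr (1.0 equiv), K2CO3, DMF, rt; then allyl bromide (1.5 equiv), 60 °C
Reagents that add atoms: benzyl bromide, BrCc1ccccc1; allyl bromide, C=CCBr
Why: Two Williamson etherifications in sequence; the 4-hydroxyl reacts at room temperature, whereas the 2-hydroxyl, hydrogen-bonded to the ketone, is alkylated only on heating with the second halide.

Step 2
Reactants: 3 2-allyloxy-4-benzyloxyacetophenone; 4 4-benzyloxybenzaldehyde
Product: 6 (E)-2'-allyloxy-4,4'-dibenzyloxychalcone, via aldol adduct 5 (not isolated)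
Conditions: KOH, EtOH, rt
Reagents that add atoms: none
Why: Claisen–Schmidt condensation; the aldol adduct dehydrates by E1cB to the conjugated E-enone, and with the ortho oxygen alkylated no flavanone can form.

Step 3
Reactants: 7 (−)-epicatechin
Product: 8 5,7,3',4'-tetra-O-benzyl-(−)-epicatechin
Conditions: BnBr (4.2 equiv), K2CO3, DMF, 0 °C → rt
Reagents that add atoms: benzyl bromide, BrCc1ccccc1
Why: Williamson etherification of the four phenols only, since carbonate does not deprotonate the secondary 3-hydroxyl and the mild conditions should leave the C2 and C3 centres untouched.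

Step 4
Reactants: 8 5,7,3',4'-tetra-O-benzyl-(−)-epicatechin
Product: 9 8-bromo-5,7,3',4'-tetra-O-benzyl-(−)-epicatechin
Conditions: NBS (1.0 equiv), CH2Cl2, −78 °C → rt
Reagents that add atoms: N-bromosuccinimide, O=C1CCC(=O)N1Br
Why: Electrophilic aromatic bromination of the trioxygenated ring D, which in the free 3-hydroxy series is known to go to C8 in preference to C6.

Step 5
Reactants: 9 8-bromo-5,7,3',4'-tetra-O-benzyl-(−)-epicatechin
Product: 10 8-bromo-3,5,7,3',4'-penta-O-benzyl-(−)-epicatechin
Conditions: NaH, BnBr, DMF, 0 °C → rt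
Reagents that add atoms: benzyl bromide, BrCc1ccccc1
Why: Williamson etherification of the secondary alkoxide, which removes the last acidic proton before the halogen–metal exchange.

Step 6
Reactants: 10 8-bromo-3,5,7,3',4'-penta-O-benzyl-(−)-epicatechin; 6 (E)-2'-allyloxy-4,4'-dibenzyloxychalcone
Product: 13 (E)-1-(2-allyloxy-4-benzyloxyphenyl)-3-(4-benzyloxyphenyl)-1-(penta-O-benzylepicatechin-8-yl)prop-2-en-1-ol (both carbinol epimers), via 8-lithio species 11 (not isolated), via aryl cerium dichloride 12 (not isolated)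
Conditions: 10, t-BuLi (2.0 equiv), THF, −78 °C; anhydrous CeCl3 (THF slurry), −78 °C; then 6, −78 → −40 °C; aq. NaHCO3; Et3N-washed silica
Reagents that add atoms: none
Why: Bromine–lithium exchange gives the C8 aryllithium, and transmetalation to the less basic, oxophilic organocerium directs it to 1,2-addition at the enone carbonyl instead of conjugate addition (organocerium carbonyl addition); the carbinol centre may form as either epimer because step 8 erases it.

Step 7
Reactants: 13 allyl-protected tertiary allylic alcohol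
Product: 14 (E)-1-(4-benzyloxy-2-hydroxyphenyl)-3-(4-benzyloxyphenyl)-1-(penta-O-benzylepicatechin-8-yl)prop-2-en-1-ol (both carbinol epimers)
Conditions: Pd(PPh3)4 (5 mol%), morpholine (5 equiv), THF, rt; pH 7–8 buffer wash; filtration through Et3N-washed silica, then amine-free by toluene azeotrope
Reagents that add atoms: none
Why: Tsuji–Trost-type deallylation, in which zerovalent palladium ionises the allyl aryl ether and morpholine traps the π-allyl complex irreversibly, under mildly basic conditions that leave the easily ionised carbinol and the benzyl ethers untouched.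

Step 8
Reactants: 14 free-phenol tertiary allylic alcohol (both carbinol epimers)
Product: 16 (2S)-7,4'-dibenzyloxy-4-(penta-O-benzylepicatechin-8-yl)flav-3-ene, via allyl cation 15 (not isolated)
Conditions: 3,3'-bis(2,4,6-triisopropylphenyl)-H8-BINOL N-triflylphosphoramide (5 mol%, enantiomer chosen for the 2S configuration), toluene (0.01 M), −78 °C; Et3N added at −78 °C before warming
Reagents that add atoms: none
Why: The strongly acidic phosphoramide protonates the tertiary, doubly benzylic allylic hydroxyl and water leaves, giving the C2–C3–C4 delocalised cation 15 (a protonated vinyl ortho-quinone methide) as a contact ion pair with the chiral anion, so both carbinol epimers converge on one intermediate. The ring A phenol oxygen then attacks the cinnamyl terminus C2 in an intramolecular SN1'-type allylic etherification; the closest known reaction type is the chiral N-triflylphosphoramide-catalysed cyclisation of 2-(1-hydroxy-1,3-diarylallyl)phenols to 2,4-diaryl-2H-chromenes. Ring C closes as a six-membered ring by 6-endo attack on the C2=C3 bond of the quinone methide form, formally an oxa-6π electrocyclisation, and the C4–C3 rotation that brings C2 under the phenol is easy because the diarylcarbenium form has a C4–C3 single bond. The new C2 stereocentre is set by the chiral counter-anion, which binds the phenol OH by hydrogen bonding and shields one face of C2, while the remote epicatechin centres are expected to add little bias. The step needs O-attack at C2 in preference to arylation of the cation by the electron-rich ring D of a second molecule, which high dilution, −78 °C and the intramolecular six-membered geometry should secure. The amine quench before warming keeps the acid-labile 2-(4-benzyloxyphenyl)chromene from reopening and losing its C2 configuration.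

Step 9
Reactants: 16 (2S)-7,4'-dibenzyloxy-4-(penta-O-benzylepicatechin-8-yl)flav-3-ene
Product: 18 (2R,3S,4S)-7,4'-dibenzyloxy-4-(penta-O-benzylepicatechin-8-yl)flavan-3-ol, via C3 borane 17 (not isolated)
Conditions: BH3·SMe2, THF, 0 °C → rt; then aq. NaOH, H2O2, 0 °C
Reagents that add atoms: hydrogen peroxide, OO
Why: Hydroboration–oxidation; syn addition of H–B from the face anti to the C2 aryl places boron on the less substituted C3 and hydrogen on C4, so the C4 epicatechinyl group ends cis to the C2 aryl, and oxidation with retention gives the C3 hydroxyl trans to both.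

Step 10
Reactants: 18 (2R,3S,4S)-flavan-3-ol
Product: 19 (2R,4S)-7,4'-dibenzyloxy-4-(penta-O-benzylepicatechin-8-yl)flavan-3-one
Conditions: Dess–Martin periodinane, CH2Cl2, rt
Reagents that add atoms: none
Why: Dess–Martin oxidation under near-neutral conditions; the 2,4-cis arrangement with both aryl groups pseudo-equatorial is also the more stable one, so C2 and C4 should not be disturbed.

Step 11
Reactants: 19 (2R,4S)-flavan-3-one
Product: 20 (2R,3R,4S)-7,4'-dibenzyloxy-4-(penta-O-benzylepicatechin-8-yl)flavan-3-ol (all-cis)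
Conditions: LiBH(s-Bu)3, THF, −78 °C; then H2O
Reagents that add atoms: none
Why: Diastereoselective ketone reduction by a bulky hydride, which should approach the face opposite the two pseudo-equatorial aryl groups and give the axial C3 alcohol cis to both, as in the known flavan-3-one route from the catechin to the epicatechin series.

Step 12
Reactants: 20 (2R,3R,4S)-heptabenzyl flavan-3-ol
Product: 21 CNP0118995.5, (2R,3R,4S)-2-(4-hydroxyphenyl)-4-[(2R,3R)-2-(3,4-dihydroxyphenyl)-3,5,7-trihydroxychroman-8-yl]chromane-3,7-diol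
Conditions: H2 (1 atm), Pd(OH)2/C, THF/MeOH, rt
Reagents that add atoms: none
Why: Catalytic hydrogenolysis of the seven benzyl ethers, under conditions that are standard for benzylated flavan-3-ol dimers and should leave the ring C and ring F benzylic C–O bonds and all five stereocentres intact.

Compound list
1 | 2,4-dihydroxyacetophenone | CC(=O)c1ccc(O)cc1O | starting material
2 | 4-benzyloxy-2-hydroxyacetophenone | CC(=O)c1ccc(OCc2ccccc2)cc1O | intermediate (not isolated)
3 | 2-allyloxy-4-benzyloxyacetophenone | CC(=O)c1ccc(OCc2ccccc2)cc1OCC=C | intermediate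
4 | 4-benzyloxybenzaldehyde | O=Cc1ccc(OCc2ccccc2)cc1 | starting material
5 | 1-(2-allyloxy-4-benzyloxyphenyl)-3-(4-benzyloxyphenyl)-3-hydroxypropan-1-one (racemic aldol adduct) | O=C(CC(O)c1ccc(OCc2ccccc2)cc1)c1ccc(OCc2ccccc2)cc1OCC=C | intermediate (not isolated)
6 | (E)-2'-allyloxy-4,4'-dibenzyloxychalcone | O=C(/C=C/c1ccc(OCc2ccccc2)cc1)c1ccc(OCc2ccccc2)cc1OCC=C | intermediate
7 | (−)-epicatechin, (2R,3R) | O[C@@H]1Cc2c(O)cc(O)cc2O[C@@H]1c1ccc(O)c(O)c1 | starting material
8 | 5,7,3',4'-tetra-O-benzyl-(−)-epicatechin | c1c(OCc9ccccc9)cc(OCc9ccccc9)c2c1O[C@H](c1ccc(OCc9ccccc9)c(OCc9ccccc9)c1)[C@H](O)C2 | intermediate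
9 | 8-bromo-5,7,3',4'-tetra-O-benzyl-(−)-epicatechin | Brc1c(OCc9ccccc9)cc(OCc9ccccc9)c2c1O[C@H](c1ccc(OCc9ccccc9)c(OCc9ccccc9)c1)[C@H](O)C2 | intermediate
10 | 8-bromo-3,5,7,3',4'-penta-O-benzyl-(−)-epicatechin | Brc1c(OCc9ccccc9)cc(OCc9ccccc9)c2c1O[C@H](c1ccc(OCc9ccccc9)c(OCc9ccccc9)c1)[C@H](OCc9ccccc9)C2 | intermediate
11 | 8-lithio-3,5,7,3',4'-penta-O-benzylepicatechin | [Li]c1c(OCc9ccccc9)cc(OCc9ccccc9)c2c1O[C@H](c1ccc(OCc9ccccc9)c(OCc9ccccc9)c1)[C@H](OCc9ccccc9)C2 | intermediate (not isolated)
12 | (3,5,7,3',4'-penta-O-benzylepicatechin-8-yl)cerium dichloride | Cl[Ce](Cl)c1c(OCc9ccccc9)cc(OCc9ccccc9)c2c1O[C@H](c1ccc(OCc9ccccc9)c(OCc9ccccc9)c1)[C@H](OCc9ccccc9)C2 | intermediate (not isolated)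
13 | (E)-1-(2-allyloxy-4-benzyloxyphenyl)-3-(4-benzyloxyphenyl)-1-(penta-O-benzylepicatechin-8-yl)prop-2-en-1-ol, both carbinol epimers | C=CCOc1cc(OCc9ccccc9)ccc1C(O)(/C=C/c1ccc(OCc9ccccc9)cc1)c1c(OCc9ccccc9)cc(OCc9ccccc9)c2c1O[C@H](c1ccc(OCc9ccccc9)c(OCc9ccccc9)c1)[C@H](OCc9ccccc9)C2 | intermediate
14 | (E)-1-(4-benzyloxy-2-hydroxyphenyl)-3-(4-benzyloxyphenyl)-1-(penta-O-benzylepicatechin-8-yl)prop-2-en-1-ol, both carbinol epimers | Oc1cc(OCc9ccccc9)ccc1C(O)(/C=C/c1ccc(OCc9ccccc9)cc1)c1c(OCc9ccccc9)cc(OCc9ccccc9)c2c1O[C@H](c1ccc(OCc9ccccc9)c(OCc9ccccc9)c1)[C@H](OCc9ccccc9)C2 | intermediate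
15 | 1-(4-benzyloxy-2-hydroxyphenyl)-3-(4-benzyloxyphenyl)-1-(penta-O-benzylepicatechin-8-yl)allyl cation, ion-paired with the phosphoramide anion | Oc1cc(OCc9ccccc9)ccc1[C+](/C=C/c1ccc(OCc9ccccc9)cc1)c1c(OCc9ccccc9)cc(OCc9ccccc9)c2c1O[C@H](c1ccc(OCc9ccccc9)c(OCc9ccccc9)c1)[C@H](OCc9ccccc9)C2 | intermediate (not isolated)
16 | (2S)-7,4'-dibenzyloxy-4-(penta-O-benzylepicatechin-8-yl)flav-3-ene | c9ccccc9COc1ccc([C@H]2Oc3cc(OCc9ccccc9)ccc3C(c3c(OCc9ccccc9)cc(OCc9ccccc9)c4c3O[C@H](c3ccc(OCc9ccccc9)c(OCc9ccccc9)c3)[C@H](OCc9ccccc9)C4)=C2)cc1 | intermediate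
17 | 3-boryl-7,4'-dibenzyloxy-4-(penta-O-benzylepicatechin-8-yl)flavan, boron and the new C4–H anti to the C2 aryl | c9ccccc9COc1ccc([C@H]2Oc3cc(OCc9ccccc9)ccc3[C@@H](c3c(OCc9ccccc9)cc(OCc9ccccc9)c4c3O[C@H](c3ccc(OCc9ccccc9)c(OCc9ccccc9)c3)[C@H](OCc9ccccc9)C4)[C@@H]2B)cc1 | intermediate (not isolated)
18 | (2R,3S,4S)-7,4'-dibenzyloxy-4-(penta-O-benzylepicatechin-8-yl)flavan-3-ol (2,3-trans, 3,4-trans, 2,4-cis) | c9ccccc9COc1ccc([C@H]2Oc3cc(OCc9ccccc9)ccc3[C@@H](c3c(OCc9ccccc9)cc(OCc9ccccc9)c4c3O[C@H](c3ccc(OCc9ccccc9)c(OCc9ccccc9)c3)[C@H](OCc9ccccc9)C4)[C@@H]2O)cc1 | intermediate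
19 | (2R,4S)-7,4'-dibenzyloxy-4-(penta-O-benzylepicatechin-8-yl)flavan-3-one (2,4-cis) | c9ccccc9COc1ccc([C@H]2Oc3cc(OCc9ccccc9)ccc3[C@@H](c3c(OCc9ccccc9)cc(OCc9ccccc9)c4c3O[C@H](c3ccc(OCc9ccccc9)c(OCc9ccccc9)c3)[C@H](OCc9ccccc9)C4)C2=O)cc1 | intermediate
20 | (2R,3R,4S)-7,4'-dibenzyloxy-4-(penta-O-benzylepicatechin-8-yl)flavan-3-ol (all-cis) | c9ccccc9COc1ccc([C@H]2Oc3cc(OCc9ccccc9)ccc3[C@@H](c3c(OCc9ccccc9)cc(OCc9ccccc9)c4c3O[C@H](c3ccc(OCc9ccccc9)c(OCc9ccccc9)c3)[C@H](OCc9ccccc9)C4)[C@H]2O)cc1 | intermediate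
21 | CNP0118995.5, (2R,3R,4S)-2-(4-hydroxyphenyl)-4-[(2R,3R)-2-(3,4-dihydroxyphenyl)-3,5,7-trihydroxychroman-8-yl]chromane-3,7-diol | Oc1ccc([C@H]2Oc3cc(O)ccc3[C@@H](c3c(O)cc(O)c4c3O[C@H](c3ccc(O)c(O)c3)[C@H](O)C4)[C@H]2O)cc1 | target

Total step count: 12
Longest linear sequence: 10 steps (7 to 21 through steps 3 to 12)

Steps most likely to fail

Step 8. The cation is stabilised by three oxygenated aryl groups, so ion pairing with the chiral anion may be loose and face selection at C2 incomplete. The product may also reopen under the acid and lose its C2 configuration. The fallback sets out from 14. An achiral acid (diphenyl phosphate, CH2Cl2, 0 °C) effects the ordinary cyclodehydration of the 2-(1-hydroxyallyl)phenol and should give 16 together with its C2 epimer, (2R)-7,4'-dibenzyloxy-4-(penta-O-benzylepicatechin-8-yl)flav-3-ene F1. Because the epicatechin unit is enantiopure, the two are diastereomers and are separated by preparative HPLC. F1 is returned to the same acid, which equilibrates C2 through cation 15, and is cycled again. The route is rejoined at 16.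

Step 9. Borane may add slowly to the congested C3=C4 bond, the C3 borane may be lost by β-aryloxy elimination with opening of ring C, or face selection may be incomplete. The fallback sets out from 16 and reaches the ketone by a path that resets both C3 and C4. Dihydroxylation (OsO4 cat., N-methylmorpholine N-oxide, acetone/H2O) gives the 3,4-cis-diol F2; either face of attack is acceptable. Parikh–Doering oxidation (SO3·pyridine, DMSO, Et3N) of the secondary hydroxyl gives the 4-hydroxyflavan-3-one F3. SmI2 in THF/MeOH at −78 °C then cleaves the tertiary benzylic C4–O bond next to the ketone. The samarium enolate, formed only towards C4, is protonated on the face anti to the C2 aryl and should give the 2,4-cis ketone, which is also the more stable epimer. The route is rejoined at 19.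

Step 6. The aryl metal may add in the conjugate sense, or fail to add because both partners are flanked by ortho substituents. The fallback sets out from 10 and assembles the three groups on the carbinol carbon in another order. Aryllithium 11 (made as in step 6, without CeCl3) is added to 2-allyloxy-4-benzyloxybenzaldehyde F4 (from purchased 4-benzyloxy-2-hydroxybenzaldehyde, allyl bromide, K2CO3, DMF) to give the diarylmethanol F5. Dess–Martin oxidation gives the diaryl ketone F6, which has no conjugate position. Lithium (4-benzyloxyphenyl)acetylide (purchased 1-benzyloxy-4-ethynylbenzene, n-BuLi, THF, −78 °C) adds to it to give the propargylic alcohol F7. Hydroxyl-directed trans-hydroalumination with NaAlH2(OCH2CH2OMe)2 in THF at 0 °C should then give the E-allylic alcohol. The route is rejoined at 13.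

Further compounds
F1 | step 8 | (2R)-7,4'-dibenzyloxy-4-(penta-O-benzylepicatechin-8-yl)flav-3-ene | c9ccccc9COc1ccc([C@@H]2Oc3cc(OCc9ccccc9)ccc3C(c3c(OCc9ccccc9)cc(OCc9ccccc9)c4c3O[C@H](c3ccc(OCc9ccccc9)c(OCc9ccccc9)c3)[C@H](OCc9ccccc9)C4)=C2)cc1
F2 | step 9 | (2R,3R,4R)-7,4'-dibenzyloxy-4-(penta-O-benzylepicatechin-8-yl)flavan-3,4-diol, both hydroxyls anti to the C2 aryl | c9ccccc9COc1ccc([C@H]2Oc3cc(OCc9ccccc9)ccc3[C@@](O)(c3c(OCc9ccccc9)cc(OCc9ccccc9)c4c3O[C@H](c3ccc(OCc9ccccc9)c(OCc9ccccc9)c3)[C@H](OCc9ccccc9)C4)[C@@H]2O)cc1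
F3 | step 9 | (2R,4R)-7,4'-dibenzyloxy-4-hydroxy-4-(penta-O-benzylepicatechin-8-yl)flavan-3-one | c9ccccc9COc1ccc([C@H]2Oc3cc(OCc9ccccc9)ccc3[C@@](O)(c3c(OCc9ccccc9)cc(OCc9ccccc9)c4c3O[C@H](c3ccc(OCc9ccccc9)c(OCc9ccccc9)c3)[C@H](OCc9ccccc9)C4)C2=O)cc1
F4 | step 6 | 2-allyloxy-4-benzyloxybenzaldehyde | O=Cc1ccc(OCc2ccccc2)cc1OCC=C
F5 | step 6 | (2-allyloxy-4-benzyloxyphenyl)(penta-O-benzylepicatechin-8-yl)methanol, both carbinol epimers | C=CCOc1cc(OCc9ccccc9)ccc1C(O)c1c(OCc9ccccc9)cc(OCc9ccccc9)c2c1O[C@H](c1ccc(OCc9ccccc9)c(OCc9ccccc9)c1)[C@H](OCc9ccccc9)C2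
F6 | step 6 | (2-allyloxy-4-benzyloxyphenyl)(penta-O-benzylepicatechin-8-yl)methanone | C=CCOc1cc(OCc9ccccc9)ccc1C(=O)c1c(OCc9ccccc9)cc(OCc9ccccc9)c2c1O[C@H](c1ccc(OCc9ccccc9)c(OCc9ccccc9)c1)[C@H](OCc9ccccc9)C2
F7 | step 6 | 1-(2-allyloxy-4-benzyloxyphenyl)-3-(4-benzyloxyphenyl)-1-(penta-O-benzylepicatechin-8-yl)prop-2-yn-1-ol, both carbinol epimers | C=CCOc1cc(OCc9ccccc9)ccc1C(O)(C#Cc1ccc(OCc9ccccc9)cc1)c1c(OCc9ccccc9)cc(OCc9ccccc9)c2c1O[C@H](c1ccc(OCc9ccccc9)c(OCc9ccccc9)c1)[C@H](OCc9ccccc9)C2
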